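Left long enough, a flask of this network keeps a mere leftover of its target, so what counts is whether it is read before it gets there.

    starting material → intermediate (k1 = 0.011 min⁻¹, Ea1 = 105 kJ mol⁻¹)
    intermediate ⇌ target (K2 = 1.4, k2 = 0.091 min⁻¹, Ea2 = 118 kJ mol⁻¹, ΔH2 = −54.0 kJ mol⁻¹)
    intermediate ⇌ isomer of the product (K3 = 190, k3 = 0.0011 min⁻¹, Ea3 = 121 kJ mol⁻¹, ΔH3 = −54.0 kJ mol⁻¹)
    starting material → decomposition product (k4 = 8.5 × 10⁻⁵ min⁻¹, Ea4 = 120 kJ mol⁻¹)
    (constants at 90 °C)

| setting | cedar | ash | alder |
|---|---|---|---|
| starting material | 1.5 M | 1.5 M | 1.5 M |
| temperature | 120 °C | 150 °C | 90 °C |
| time | 4.0 h | 4.0 h | 4.0 h |

- the list of constants is for 90 °C, to be carried to other temperatures by the activation energies and enthalpies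

- the flask with the highest amount of target, in percent of the starting material charged ("all alike" if they lie within 1.5 percentage points) (cedar / ash / alder / all alike)
- final target, as a percentage of the starting material charged, in cedar
- final target, as a percentage of the starting material charged, in ash
- final target, as a percentage of the starting material charged, in alder

Take the end state first. Intermediate, target and isomer of the product then stand as one to the target constant to the isomer constant, so the leftover of target is the target constant over the sum of the three. The leftover is 0.728% in alder. The two steps share an enthalpy of −54.0 kJ mol⁻¹, so heat barely moves it:

- cedar: target constant 0.358, isomer constant 48.5, leftover 0.717%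
- ash: target constant 0.111, isomer constant 15.0, leftover 0.686%

The end states therefore lie close together, and the question becomes how far each approach has gone. Now the ladder in alder, fastest first:

- target and intermediate exchange in 6.41 min
- starting material lives 90.2 min
- the reading comes at 4.0 h
- the pool of intermediate plus target drains in 35.9 h

That last rung is the drain time: one over the sum of the forward isomer constant divided by one plus the target constant, and the forward isomer constant divided by the isomer constant. With heat it falls:

- cedar: forward constant 0.0234 min⁻¹, drain time 56.4 min, so the reading stands at 4.26 drain times
- ash: forward constant 0.323 min⁻¹, drain time 3.20 min, so the reading stands at 75.0 drain times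
- alder: the reading stands at 0.111 drain times

Alder is thus under kinetic control, and ash under thermodynamic control. This reckoning gives ash its leftover, 0.686%, with the side step to decomposition product left out. Cedar gets the leftover plus the target share of the undrained pool, 1.09%. Alder gets the target share of a consecutive pool, 49.8%, the highest.

The forecast also names alder, with 1.13% in cedar, above this reckoning, and 0.68% in ash and 49.5% in alder, both below it . Its ground: “it is the only flask that stays under kinetic control”.

The simulation gives alder, with 1.12% in cedar, 0.676% in ash and 49.5% in alder.

In alder, starting material still fed the pool up to the reading, falling to 6.99% at 4.00 h, while isomer of the product had reached 7.12%. In ash, starting material stood at 0% by 2.00 h, and target already read 0.676%, as it still did at 40.0 h; a drain time of 3.20 min puts the asked reading at 75.0 of them. Ash read at 6.0 h stands at 112 drain times, so the reckoning again gives the leftover, 0.686%; the computed value is 0.676%.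

The rate constants were set for the occasion.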